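Target does not stay target.

    first complex ⇌ loaded enzyme + first product (K1 = 0.0062 M, k1 = 73 s⁻¹)
    second complex → free enzyme + target (k2 = 530 s⁻¹)
    target + free enzyme ⇌ isomer of the product + free enzyme, rate k3*[free enzyme]*[target] forward; the back reaction follows from the equilibrium constant (K3 = 2.3, k3 = 6300 L mol⁻¹ s⁻¹)
    second substrate + loaded enzyme ⇌ second complex (K4 = 190 L mol⁻¹, k4 = 6.3 × 10⁵ L mol⁻¹ s⁻¹)
    starting material + free enzyme ⇌ first complex (K5 = 40 L mol⁻¹, k5 = 1.1 × 10⁶ L mol⁻¹ s⁻¹)

common to all: free enzyme 0.15 µM
- north: starting material 11 mM; second substrate 19.8 mM; time 50 min; everything together in a closed stirred flask, run for 50 min
- south: starting material 11 mM; second substrate 19.8 mM (fed, over 40.0 min); time 50 min; all but second substrate at the start; second substrate goes in evenly over 40.0 min, the run ends at 50 min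
- north-east: starting material 11 mM (fed, over 40.0 min); second substrate 19.8 mM; time 50 min; a stirred flask in which starting material is dosed at a steady rate over 40.0 min without added volume, worked up at 50 min
- south-west: starting material 11 mM; second substrate 19.8 mM; a single well-mixed tank run continuously and read at steady state, 50 min in it on average

- the set-up with the highest share of target in all that became target or isomer of the product, at the outlet or at the end ("none" if the first two lie within 2 percentage points) (north / south / north-east / south-west / none)
- share of target in all that became target or isomer of the product, at the outlet or at the end, north
- share of target in all that became target or isomer of the product, at the outlet or at the end, south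
- share of target in all that became target or isomer of the product, at the outlet or at the end, north-east
- share of target in all that became target or isomer of the product, at the outlet or at the end, south-west

- the stated concentrations are those of everything mixed, before any reaction; amounts are the same in each set-up
- the feed brings no volume worth counting
- run time (north): 50 min

Free enzyme interconverts target and isomer of the product, a case of kinetic against thermodynamic control, so the share of target can be reckoned as an equilibrium share plus a correction. The equilibrium share is 1 over 1 plus the isomerisation constant, 30.3%. Freshly formed product is target, so its excess over that share starts at the remaining fraction, 69.7%, and decays at the forward rate constant times free enzyme times 1.43. The relaxation count, that decay rate times the run time with the whole catalyst free, is 4.07. Multiplied by the free fraction of the catalyst, it gives the working count m.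

Taking step 5 at equilibrium and neglecting the other bound forms, the free fraction at the full charge of starting material is 69.4%, so m is 2.82. In north, with formation taken as steady, the mean surviving excess is (1 − e^(−m))/m, which puts the share at 53.5%.

In north-east, formation is taken to rise in proportion to time, which favours young product. The surviving excess becomes 2/m minus 2(1 − e^(−m))/m squared, and the share comes to 63.2%. The weak link is the free fraction, so dosed starting material is now taken at half its charge. Reforged, the free fraction is 82.0%, m is 3.33, and the share is 60.0%, higher than north.

The forecast chose north-east, with 49% for north, 53% for south, 65% for north-east and 47% for south-west: “Dosing the starting material keeps formation late and total conversion low”. It stands below this reckoning for north and above it for north-east.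

The simulation gives north-east, with 47.5%, 48.9%, 57.1% and 46.8% in the same order, so the forecast for north-east is 7.9 percentage points high.

In north-east, starting material stood at 68.2% of its charge at the end of the feed, with free enzyme, the resting state, at 73.8% of the catalyst, and half the turnover of the step from first complex to loaded enzyme and first product was done by 31.8 min. At 50.0 min, target held 24.9% of the charge and isomer of the product 18.7%, while free enzyme at 77.3% gives a count of 3.15.

In the neighbouring flask, north-east with 3.7 × 10⁻⁵ mM of free enzyme, the count scales with the catalyst to 0.822, the free fraction kept as reforged, and the same reckoning gives 84.3%. The computed share there is 84.5%, with 11.1% of the charge as target and 2.03% as isomer of the product.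

(Its constants were set for the occasion; the result is computed.)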